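**Strategy.** With longipinane numbering (C1 ketone, C2=C3, cyclobutane C4–C5–C11–C10, C6 gem-dimethyl, C7–C9 oxygenated), the route rests on the C4–C10 bond of the four-membered ring. The 9-hydroxyl sits next to quaternary C10 and anti to C10–C4, so it is read as the remnant of a C9–C10 oxirane that C4 opens in a 4-exo-tet attack. C4 is the α′-carbon of a transposed enone (C3 ketone), turned afterwards into the 3-methyl-2-en-1-one. The precursor is a cis-fused cyclohexenone–epoxycycloheptanol made by Diels–Alder reaction and ring-closing metathesis. One operation closes the cyclobutane and sets C4, C10 and, by retention, C9.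

Key step: step 11

Assumption: compounds 5 and 9 and (+)-Ipc2BOMe are taken as purchasable; the Diels–Alder catalyst enantiomer in step 5 is the one predicted by the usual binding model, and its mirror image serves if the facial sense is the reverse.

Step 1
Reactants: 1 3-hydroxy-2,2-dimethylpropanal; 2 1-(triphenyl-λ5-phosphanylidene)propan-2-one
Product: 3 (E)-6-hydroxy-5,5-dimethylhex-3-en-2-one
Conditions: toluene, 90 °C
Reagents that add atoms: none
Why: Wittig olefination with a stabilised ylide should give the E-enone, and the aldehyde has a quaternary α-carbon so it can neither enolise nor dehydrate.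

Step 2
Reactants: 3 (E)-6-hydroxy-5,5-dimethylhex-3-en-2-one
Product: 4 (E)-2,2-dimethyl-5-oxohex-3-enal
Conditions: PhI(OAc)2, TEMPO (10 mol %), CH2Cl2, rt
Reagents that add atoms: none
Why: Oxoammonium (TEMPO) oxidation of the primary alcohol should stop at the non-enolisable aldehyde and leave the enone alone.

Step 3
Reactants: 4 (E)-2,2-dimethyl-5-oxohex-3-enal; 5 3-(methoxymethoxy)prop-1-ene
Product: 7 (3E,6S,7S)-6-hydroxy-7-(methoxymethoxy)-5,5-dimethylnona-3,8-dien-2-one, via borinate ester 6 (not isolated)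
Conditions: 5, s-BuLi, THF, −78 °C; (+)-Ipc2BOMe; BF3·OEt2; then 4, −78 °C; HOCH2CH2NH2 work-up
Reagents that add atoms: none
Why: Brown alkoxyallylboration: the (Z)-γ-alkoxyallylborane adds through a chair transition state to give the syn pair (C7 and C8 of the target), the isopinocampheyl groups from (−)-α-pinene select the aldehyde face, and the aldehyde reacts far faster than the enone ketone.

Step 4
Reactants: 7 (3E,6S,7S)-6-hydroxy-7-(methoxymethoxy)-5,5-dimethylnona-3,8-dien-2-one
Product: 8 (3E,6S,7S)-2,6-bis[(tert-butyldimethylsilyl)oxy]-7-(methoxymethoxy)-5,5-dimethylnona-1,3,8-triene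
Conditions: TBSOTf (2.5 equiv), Et3N, CH2Cl2, −78 → 0 °C
Reagents that add atoms: tert-butyldimethylsilyl trifluoromethanesulfonate, CC(C)(C)[Si](C)(C)OS(=O)(=O)C(F)(F)F
Why: Soft enolisation and O-silylation: the hindered hydroxyl is capped and the methyl ketone, whose only α-hydrogens are on the methyl group, becomes the 2-silyloxy-1,3-diene.

Step 5
Reactants: 8 (3E,6S,7S)-2,6-bis[(tert-butyldimethylsilyl)oxy]-7-(methoxymethoxy)-5,5-dimethylnona-1,3,8-triene; 9 (E)-4-chlorobut-3-en-2-one
Product: 10 1-[(1R,2S,6S)-4-[(tert-butyldimethylsilyl)oxy]-6-chloro-2-[(3S,4S)-3-[(tert-butyldimethylsilyl)oxy]-4-(methoxymethoxy)-2-methylhex-5-en-2-yl]cyclohex-3-en-1-yl]ethan-1-one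
Conditions: (S)-1-(2-methylphenyl)-3,3-diphenyltetrahydro-1H,3H-pyrrolo[1,2-c][1,3,2]oxazaborole (20 mol %), HN(SO2CF3)2 (20 mol %), CH2Cl2, −78 → −40 °C
Reagents that add atoms: none
Why: Diels–Alder reaction under chiral oxazaborolidinium Lewis acid catalysis: the silyloxy group and the substituted diene terminus direct the acetyl-bearing carbon next to the side chain, the endo mode places acetyl cis to the side chain (C11 and C5 of the target), the E-dienophile puts chlorine trans to acetyl, and the catalyst is relied on for the diene face.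

Step 6
Reactants: 10 the Diels–Alder adduct
Product: 11 tert-butyl{[(3S,4R,5S)-5-chloro-3-[(3S,4S)-3-[(tert-butyldimethylsilyl)oxy]-4-(methoxymethoxy)-2-methylhex-5-en-2-yl]-4-(prop-1-en-2-yl)cyclohex-1-en-1-yl]oxy}dimethylsilane
Conditions: Cp2TiMe2, toluene, 65 °C
Reagents that add atoms: bis(cyclopentadienyl)dimethyltitanium Cp2TiMe2, C[Ti](C)(C1C=CC=C1)C1C=CC=C1
Why: Petasis methylenation through a non-basic titanium carbene should turn the acetyl group into the isopropenyl group without epimerising the neighbouring stereocentre or eliminating HCl.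

Step 7
Reactants: 11 the isopropenyl silyl enol ether
Product: 13 (4R,5S)-5-[(3S,4S)-3-[(tert-butyldimethylsilyl)oxy]-4-(methoxymethoxy)-2-methylhex-5-en-2-yl]-4-(prop-1-en-2-yl)cyclohex-2-en-1-one, via chloro ketone 12 (not isolated)
Conditions: Bu4NF/AcOH (1:1), THF, 0 °C; then Et3N, rt
Reagents that add atoms: none
Why: Fluoride cleaves the silyl enol ether much faster than the hindered secondary silyl ether, and Et3N then causes E1cB loss of HCl toward the only acidic side to give the cyclohex-2-enone.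

Step 8
Reactants: 13 the methoxymethyl-protected enone
Product: 14 (4R,5S)-5-[(3S,4S)-3-[(tert-butyldimethylsilyl)oxy]-4-hydroxy-2-methylhex-5-en-2-yl]-4-(prop-1-en-2-yl)cyclohex-2-en-1-one
Conditions: B-bromocatecholborane, CH2Cl2, −78 °C; aq. NaHCO3
Reagents that add atoms: none
Why: Lewis acid cleavage of the acetal-type ether at low temperature should free the allylic hydroxyl while the silyl ether, the enone and the alkenes survive.

Step 9
Reactants: 14 the allylic alcohol
Product: 15 (4aR,7S,8S,9aS)-8-[(tert-butyldimethylsilyl)oxy]-7-hydroxy-5,9,9-trimethyl-1,4a,7,8,9,9a-hexahydro-2H-benzo[7]annulen-2-one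
Conditions: second-generation Grubbs catalyst (H2IMes)(PCy3)Cl2Ru=CHPh (5 mol %), CH2Cl2, 40 °C
Reagents that add atoms: none
Why: Ring-closing metathesis between the vinyl and isopropenyl groups, held cis on the cyclohexenone, should close the seven-membered ring as the trisubstituted C9=C10 alkene.

Step 10
Reactants: 15 the cis-fused bicyclic dienone
Product: 16 the 5,6-epoxide of 15 whose oxirane oxygen is cis to the 7-hydroxyl (benzo[7]annulene numbering; C10–C9 oxirane in longipinane numbering)
Conditions: VO(acac)2 (5 mol %), t-BuOOH, CH2Cl2, 0 °C → rt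
Reagents that add atoms: tert-butyl hydroperoxide, CC(C)(C)OO
Why: Hydroxyl-directed vanadium-catalysed epoxidation delivers oxygen syn to the allylic hydroxyl, which sets C9 and places the oxirane anti to the later C4–C10 bond, and the electron-poor enone is inert.

Step 11
Reactants: 16 the syn-epoxy alcohol
Product: 18 7-O-(tert-butyldimethylsilyl)-7,8,9-trihydroxy-15-norlongipin-1-en-3-one, via lithium dienolate 17 (not isolated)
Conditions: LiN(iPr)2 (2.5 equiv), THF, −78 °C (16 added to the base) → 0 °C; AcOH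
Reagents that add atoms: none
Why: LiN(iPr)2 removes the hydroxyl proton and then the kinetically most acidic α′-hydrogen (C4) of the enone to give cross-conjugated dienolate 17, whose α′-carbon attacks C10 of the oxirane opposite to the C–O bond. The closest known reaction types are the Stork epoxynitrile cyclisation, in which a carbanion prefers the four-membered ring over the 5-endo alternative, and the enolate alkylation route to bicyclo[3.1.1]heptan-2-ones. The cyclobutane C4–C5–C11–C10 closes in the 4-exo-tet mode, the six- and seven-membered rings being already present. Quaternary C10 is set by inversion, C4 by the cis ring fusion at C5 and C11 that lets the enolate reach only one face, and C9 keeps the oxygen placed in step 10, so 9-OH ends cis to 8-OH. The step needs α′- over γ-deprotonation (kinetic base, inverse addition), C- over O-alkylation (lithium enolate in THF without polar additive) and attack at C10 not C9 (exo preference), and the cis alkoxide cannot undergo Payne rearrangement and should hold Li+ at the oxirane oxygen. The product cannot enolise again because C4 and C11 are bridgeheads, which makes the closure irreversible.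

Step 12
Reactants: 18 the tricyclic enone diol
Product: 19 the 8,9-O-isopropylidene derivative of 18
Conditions: 2,2-dimethoxypropane, PPTS (cat.), CH2Cl2, rt
Reagents that add atoms: 2,2-dimethoxypropane, COC(C)(C)OC
Why: Acid-catalysed transacetalisation protects the cis-8,9-diol, the only 1,2-diol present.

Step 13
Reactants: 19 the acetonide enone
Product: 20 7-O-(tert-butyldimethylsilyl)-8,9-O-isopropylidenelongipin-1-ene-3,7,8,9-tetrol
Conditions: MeLi, Et2O, −78 °C; aq. NH4Cl
Reagents that add atoms: methyllithium, [Li]C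
Why: 1,2-Addition of MeLi to the enone carbonyl, which has no enolisable hydrogen because C4 and C11 are bridgeheads, should give the tertiary allylic alcohol, whose configuration (methyl expected anti to the C14 methyl side) is lost in the next step.

Step 14
Reactants: 20 the tertiary allylic alcohol
Product: 21 7-O-(tert-butyldimethylsilyl)-8,9-O-isopropylidene-7,8,9-trihydroxylongipin-2-en-1-one
Conditions: [C5H5NH][CrO3Cl] (pyridinium chlorochromate), NaOAc, 4 Å sieves, CH2Cl2, rt
Reagents that add atoms: pyridinium chlorochromate, c1cc[nH+]cc1.[O-][Cr](=O)(=O)Cl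
Why: Babler–Dauben oxidative transposition: the tertiary allylic chromate ester undergoes a [3,3] shift and oxidation to give the 3-methyl-2-en-1-one.

Step 15
Reactants: 21 the silyl-protected methyl enone
Product: 22 8,9-O-isopropylidene-7,8,9-trihydroxylongipin-2-en-1-one
Conditions: Bu4NF, THF, 50 °C; aq. NH4Cl
Reagents that add atoms: none
Why: Fluoride desilylation frees the C7 hydroxyl, and the acetonide and enone are stable to Bu4NF.

Step 16
Reactants: 22 the C7 alcohol; 23 (Z)-2-methylbut-2-enoic acid (angelic acid)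
Product: 24 7-O-angeloyl-8,9-O-isopropylidene-7,8,9-trihydroxylongipin-2-en-1-one
Conditions: 23, 2,4,6-trichlorobenzoyl chloride, Et3N, toluene, rt; then 22, DMAP, toluene, 80 °C
Reagents that add atoms: none
Why: Yamaguchi esterification through the pre-formed mixed anhydride acylates the only free hydroxyl and should keep the Z geometry of the angelate.

Step 17
Reactants: 24 the angelate acetonide
Product: 25 7-angeloyloxy-8,9-dihydroxylongipin-2-en-1-one
Conditions: AcOH/H2O (4:1), 45 °C
Reagents that add atoms: none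
Why: Mild acid hydrolysis of the acetonide releases the cis-8,9-diol without touching the ester or the enone.

Step 18
Reactants: 25 the angelate diol; 26 3-methylbutanoic anhydride
Product: 27 (4R,5S,7S,8S,9S,10R,11R)-7-angeloyloxy-9-hydroxy-8-(3-methylbutanoyloxy)longipin-2-en-1-one (CNP0128158.1)
Conditions: DMAP (cat.), pyridine, CH2Cl2, −20 → 0 °C
Reagents that add atoms: none
Why: DMAP-catalysed site-selective acylation: the C8 hydroxyl, flanked by two methine carbons, should react well ahead of the C9 hydroxyl that is neopentyl-like next to quaternary C10.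

**Compound list**

1 | 3-hydroxy-2,2-dimethylpropanal | OCC(C)(C)C=O | starting material
2 | 1-(triphenyl-λ5-phosphanylidene)propan-2-one | CC(=O)C=P(c1ccccc1)(c1ccccc1)c1ccccc1 | starting material
3 | (E)-6-hydroxy-5,5-dimethylhex-3-en-2-one | CC(=O)/C=C/C(C)(C)CO | intermediate
4 | (E)-2,2-dimethyl-5-oxohex-3-enal | CC(=O)/C=C/C(C)(C)C=O | intermediate
5 | 3-(methoxymethoxy)prop-1-ene | C=CCOCOC | starting material
6 | bis(isopinocampheyl)borinate ester of 7 (boron on the C6 oxygen) | C=C[C@H](OCOC)[C@@H](OB([C@H]1C[C@H]2C[C@@H]([C@@H]1C)C2(C)C)[C@H]1C[C@H]2C[C@@H]([C@@H]1C)C2(C)C)C(C)(C)/C=C/C(C)=O | intermediate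
7 | (3E,6S,7S)-6-hydroxy-7-(methoxymethoxy)-5,5-dimethylnona-3,8-dien-2-one | C=C[C@H](OCOC)[C@@H](O)C(C)(C)/C=C/C(C)=O | intermediate
8 | (3E,6S,7S)-2,6-bis[(tert-butyldimethylsilyl)oxy]-7-(methoxymethoxy)-5,5-dimethylnona-1,3,8-triene | C=C[C@H](OCOC)[C@@H](O[Si](C)(C)C(C)(C)C)C(C)(C)/C=C/C(=C)O[Si](C)(C)C(C)(C)C | intermediate
9 | (E)-4-chlorobut-3-en-2-one | CC(=O)/C=C/Cl | starting material
10 | 1-[(1R,2S,6S)-4-silyloxy-6-chloro-2-(side chain)cyclohex-3-en-1-yl]ethan-1-one (acetyl cis to side chain, chlorine trans to acetyl) | C=C[C@H](OCOC)[C@@H](O[Si](C)(C)C(C)(C)C)C(C)(C)[C@H]1C=C(O[Si](C)(C)C(C)(C)C)C[C@H](Cl)[C@H]1C(C)=O | intermediate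
11 | isopropenyl analogue of 10 | C=C[C@H](OCOC)[C@@H](O[Si](C)(C)C(C)(C)C)C(C)(C)[C@H]1C=C(O[Si](C)(C)C(C)(C)C)C[C@H](Cl)[C@H]1C(C)=C | intermediate
12 | (3S,4R,5S)-3-chloro-4-(prop-1-en-2-yl)-5-(side chain)cyclohexan-1-one | C=C[C@H](OCOC)[C@@H](O[Si](C)(C)C(C)(C)C)C(C)(C)[C@H]1CC(=O)C[C@H](Cl)[C@H]1C(C)=C | intermediate
13 | (4R,5S)-5-[(3S,4S)-3-silyloxy-4-(methoxymethoxy)-2-methylhex-5-en-2-yl]-4-(prop-1-en-2-yl)cyclohex-2-en-1-one | C=C[C@H](OCOC)[C@@H](O[Si](C)(C)C(C)(C)C)C(C)(C)[C@H]1CC(=O)C=C[C@H]1C(C)=C | intermediate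
14 | (4R,5S)-5-[(3S,4S)-3-silyloxy-4-hydroxy-2-methylhex-5-en-2-yl]-4-(prop-1-en-2-yl)cyclohex-2-en-1-one | C=C[C@H](O)[C@@H](O[Si](C)(C)C(C)(C)C)C(C)(C)[C@H]1CC(=O)C=C[C@H]1C(C)=C | intermediate
15 | (4aR,7S,8S,9aS)-8-[(tert-butyldimethylsilyl)oxy]-7-hydroxy-5,9,9-trimethyl-1,4a,7,8,9,9a-hexahydro-2H-benzo[7]annulen-2-one | CC(C)(C)[Si](C)(C)O[C@@H]1[C@@H](O)C=C(C)[C@@H]2C=CC(=O)C[C@@H]2C1(C)C | intermediate
16 | 5,6-epoxide of 15, oxirane oxygen cis to the 7-hydroxyl | CC(C)(C)[Si](C)(C)O[C@@H]1[C@@H](O)[C@H]3O[C@@]3(C)[C@@H]2C=CC(=O)C[C@@H]2C1(C)C | intermediate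
17 | dilithium alkoxide dienolate of 16 | CC(C)(C)[Si](C)(C)O[C@@H]1[C@@H](O[Li])[C@H]3O[C@@]3(C)[C@@H]2C=CC(O[Li])=C[C@@H]2C1(C)C | intermediate
18 | 7-O-(tert-butyldimethylsilyl)-7,8,9-trihydroxy-15-norlongipin-1-en-3-one | CC(C)(C)[Si](C)(C)O[C@@H]1[C@@H](O)[C@@H](O)[C@@]2(C)[C@@H]3C=CC(=O)[C@H]2[C@@H]3C1(C)C | intermediate
19 | 8,9-O-isopropylidene derivative of 18 | CC(C)(C)[Si](C)(C)O[C@@H]1[C@H]4OC(C)(C)O[C@H]4[C@@]2(C)[C@@H]3C=CC(=O)[C@H]2[C@@H]3C1(C)C | intermediate
20 | 7-O-(tert-butyldimethylsilyl)-8,9-O-isopropylidenelongipin-1-ene-3,7,8,9-tetrol | CC(C)(C)[Si](C)(C)O[C@@H]1[C@H]4OC(C)(C)O[C@H]4[C@@]2(C)[C@@H]3C=C[C@](C)(O)[C@H]2[C@@H]3C1(C)C | intermediate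
21 | 7-O-(tert-butyldimethylsilyl)-8,9-O-isopropylidene-7,8,9-trihydroxylongipin-2-en-1-one | CC(C)(C)[Si](C)(C)O[C@@H]1[C@H]4OC(C)(C)O[C@H]4[C@@]2(C)[C@@H]3C(=O)C=C(C)[C@H]2[C@@H]3C1(C)C | intermediate
22 | 8,9-O-isopropylidene-7,8,9-trihydroxylongipin-2-en-1-one | O[C@@H]1[C@H]4OC(C)(C)O[C@H]4[C@@]2(C)[C@@H]3C(=O)C=C(C)[C@H]2[C@@H]3C1(C)C | intermediate
23 | (Z)-2-methylbut-2-enoic acid (angelic acid) | C/C=C(/C)C(=O)O | starting material
24 | 7-O-angeloyl-8,9-O-isopropylidene-7,8,9-trihydroxylongipin-2-en-1-one | C/C=C(/C)C(=O)O[C@@H]1[C@H]4OC(C)(C)O[C@H]4[C@@]2(C)[C@@H]3C(=O)C=C(C)[C@H]2[C@@H]3C1(C)C | intermediate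
25 | 7-angeloyloxy-8,9-dihydroxylongipin-2-en-1-one | C/C=C(/C)C(=O)O[C@@H]1[C@@H](O)[C@@H](O)[C@@]2(C)[C@@H]3C(=O)C=C(C)[C@H]2[C@@H]3C1(C)C | intermediate
26 | 3-methylbutanoic anhydride | CC(C)CC(=O)OC(=O)CC(C)C | starting material
27 | (4R,5S,7S,8S,9S,10R,11R)-7-angeloyloxy-9-hydroxy-8-(3-methylbutanoyloxy)longipin-2-en-1-one (CNP0128158.1) | C/C=C(/C)C(=O)O[C@@H]1[C@@H](OC(=O)CC(C)C)[C@@H](O)[C@@]2(C)[C@@H]3C(=O)C=C(C)[C@H]2[C@@H]3C1(C)C | target

**Step count and risks**

Total step count: 18. Longest linear sequence: 18 steps (1 to 27).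

Step 11 (most likely to fail). The dienolate may alkylate on oxygen to give a bridged enol ether, the base may remove the γ-hydrogen at C11 and open the oxirane by elimination, or substitution at the fully substituted oxirane carbon may be too slow. The fallback changes from an anionic to a Lewis acid-driven, Mukaiyama-type closure and sets out from 16. LiN(iPr)2 and Me3SiCl at −78 °C would give the trimethylsilyl dienol ether that also carries a trimethylsilyl ether on the 8-oxygen, F1. TiCl4 in CH2Cl2 at −78 °C would then ionise the oxirane at tertiary C10 and let the enol ether carbon C4 capture it from the only face it can reach. Aqueous work-up removes the silyl groups and the fallback rejoins the route at 18.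

Step 5. The chiral diene and the chiral catalyst may be mismatched, or the ether oxygens may tie up the Lewis acid, so that the cycloaddition shows poor facial selectivity or stalls. The fallback runs the cycloaddition before any side-chain stereocentre exists and sets out from 3.
- TBSOTf and Et3N would give the bis-silyl diene F2.
- The same catalysed Diels–Alder reaction with 9 would give the cis adduct F3, now under catalyst control alone.
- Cp2TiMe2 would give the isopropenyl compound F4.
- Excess Bu4NF followed by Et3N would give the hydroxy enone F5.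
- TEMPO and PhI(OAc)2 would give the aldehyde F6.
- The alkoxyallylboration of step 3 would give the syn adduct F7 under reagent control.
- TBSOTf with 2,6-lutidine would then rejoin the route at 13.

Step 16. Acylation of the hindered C7 hydroxyl may be incomplete and the angelate may isomerise to the E (tiglate) ester at 80 °C. The fallback builds the Z alkene on the alcohol and sets out from 22. Esterification with 2-[bis(2,2,2-trifluoroethoxy)phosphoryl]propanoic acid (DCC, DMAP) would give the phosphonate ester F8. Still–Gennari olefination (KN(SiMe3)2, 18-crown-6, acetaldehyde, THF, −78 °C) would then give the (Z)-2-methylbut-2-enoate and rejoin the route at 24.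

Further compounds
F1 | step 11 | bis(trimethylsilyl) derivative of 16 (silyl dienol ether and 8-O-silyl ether) | CC(C)(C)[Si](C)(C)O[C@@H]1[C@@H](O[Si](C)(C)C)[C@H]3O[C@@]3(C)[C@@H]2C=CC(O[Si](C)(C)C)=C[C@@H]2C1(C)C
F2 | step 5 | (E)-2,6-bis[(tert-butyldimethylsilyl)oxy]-5,5-dimethylhexa-1,3-diene | C=C(O[Si](C)(C)C(C)(C)C)/C=C/C(C)(C)CO[Si](C)(C)C(C)(C)C
F3 | step 5 | 1-[(1R,2S,6S)-4-silyloxy-6-chloro-2-(1-silyloxy-2-methylpropan-2-yl)cyclohex-3-en-1-yl]ethan-1-one | CC(C)(C)[Si](C)(C)OCC(C)(C)[C@H]1C=C(O[Si](C)(C)C(C)(C)C)C[C@H](Cl)[C@H]1C(C)=O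
F4 | step 5 | isopropenyl analogue of F3 | CC(C)(C)[Si](C)(C)OCC(C)(C)[C@H]1C=C(O[Si](C)(C)C(C)(C)C)C[C@H](Cl)[C@H]1C(C)=C
F5 | step 5 | (4R,5S)-5-(1-hydroxy-2-methylpropan-2-yl)-4-(prop-1-en-2-yl)cyclohex-2-en-1-one | OCC(C)(C)[C@H]1CC(=O)C=C[C@H]1C(C)=C
F6 | step 5 | 2-methyl-2-[(1S,6R)-5-oxo-6... ring as in F5]propanal, the aldehyde of F5 | O=CC(C)(C)[C@H]1CC(=O)C=C[C@H]1C(C)=C
F7 | step 5 | (4R,5S)-5-[(3S,4S)-3-hydroxy-4-(methoxymethoxy)-2-methylhex-5-en-2-yl]-4-(prop-1-en-2-yl)cyclohex-2-en-1-one | C=C[C@H](OCOC)[C@@H](O)C(C)(C)[C@H]1CC(=O)C=C[C@H]1C(C)=C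
F8 | step 16 | 2-[bis(2,2,2-trifluoroethoxy)phosphoryl]propanoate ester of 22 | CC(C(=O)O[C@@H]1[C@H]4OC(C)(C)O[C@H]4[C@@]2(C)[C@@H]3C(=O)C=C(C)[C@H]2[C@@H]3C1(C)C)P(=O)(OCC(F)(F)F)OCC(F)(F)F
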